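The question was how much complex with one exchanged the flask would hold at 80 min, 6.0 h and 25 h, and I answered it with a bracket.

in all of them: starting complex 0.37 M; incoming ligand 0.351 M

| charge | leaving ligand | remark | time |
|---|---|---|---|
| elm | 0.37 M | the very flask that is asked about, followed so far |  |
| flask | 0.370 M |  | 25 h |

elm run (percent of the starting complex charged)

| time / h | complex with one exchanged / % | starting complex / % |
|---|---|---|
| 1.00 | 5.1 | 94.4 |
| 2.00 | 6.7 | 93.7 |
| 3.00 | 10.4 | 89.0 |
| 4.00 | 11.5 | 86.3 |
| 5.00 | 14.5 | 82.3 |
| 6.00 | 17.5 | 81.5 |
| 8.00 | 19.7 | 76.5 |

(scatter of a reading: 1 percentage point)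

* amount of complex with one exchanged in percent of the starting complex charged, at 80 min, 6.0 h and 25 h

Incoming ligand, the limiting reagent, was charged at 0.949 of the starting complex. I therefore let both fall by nearly the same fraction of their charge, which gives a second-order curve for m, the fraction of starting complex left. I called the time in which m falls to half at these charges the pair time, τ = 26.0 h, read from the last reading:

m = 1 / (1 + t/τ), so lost by 25 h: 49.0%

That reading also left a shortfall of 3.80%, which I took as complex with two exchanged. For my upper bound I let that amount stand and nothing more pass on. For my lower bound I let the second step run one way, with a selectivity factor r read from shortfall ≈ (r/2)·lost²: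

upper: 45.2%

r = 1.38; lower: (m^r − m)/(1 − r) = 30.3%

I committed to the middle, 37.8%. The same sum, lost minus (r/2)·lost², gave 4.71% at 80 min and 16.3% at 6.0 h.

The forecast said 4.6%, 16.5% and 39%, the last inside my bracket, adding: “The uncertainty is mainly in the second step”.

The flask gave 4.70%, 16.4% and 40.8%, the last also inside.

    starting complex + incoming ligand → leaving ligand + complex with one exchanged (k = 0.00183 L mol⁻¹ min⁻¹)
    complex with one exchanged + incoming ligand ⇌ leaving ligand + complex with two exchanged (K = 0.530, k = 0.00283 L mol⁻¹ min⁻¹)

The first step ran throughout: at 12.5 h the flask held 68.4% starting complex, where τ gives 67.5%, and at 25 h it held 53.2%, where τ gives 51.0%. The second step ran both ways beside it, with a relaxation half-life of 2.89 h at 25.0 h, short against the run, while complex with one exchanged was made 5.09 times faster than used up at 8.12 h, and complex with two exchanged reached 5.92% at 25.0 h.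

The data come from a simulation from invented constants, noise included.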